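Ring A carries oxygen at C8a and at C7, a 1,3-pattern that identifies it as a disguised cyclohexane-1,3-dione. In that hydroaromatic form O1–C8a=C4a–C4=O is the vinylogous ester of a 2,3-dihydropyran-4-one. Ring C is therefore cut at C2–C3 and O1–C8a. A single operation, enantioselective γ-aldol addition of a ring-fused 1,3-bis(silyloxy)diene to silylated 4-hydroxybenzaldehyde followed by acid cyclodehydration, makes both bonds, ring C and both stereocentres. The diene comes from a 2-(arylacetyl)cyclohexanone whose future C7 carbonyl is a dioxolane and whose aryl group carries bromine. A Heck reaction then adds the chalcone arm, ring A is unmasked and aromatised, and all silyl ethers fall together.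

Key step: step 6

Remark: chromanone numbering (O1, C2, C3, C4, C4a, C5–C8, C8a) is used for all intermediates. The target is (2R,3S), with the two aryl groups trans and an E enone. TBS = tert-butyldimethylsilyl, TMS = trimethylsilyl.
Assumption: (R)-BINOL is taken to open the Re face of the aromatic aldehyde, as in related titanium–BINOL additions of allyl and silyl enol nucleophiles. If the sense proves opposite, (S)-BINOL is used and nothing else changes.

Step 1
Reactants: 1 2-(5-bromo-2-hydroxyphenyl)acetic acid
Product: 3 2-[5-bromo-2-(tert-butyldimethylsilyloxy)phenyl]acetic acid, via silyl ester 2 (not isolated)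
Conditions: TBSCl (2.3 equiv), imidazole (2.5 equiv), DMF, rt; then THF/AcOH/H2O added to the same flask, rt
Reagents that add atoms: tert-butyldimethylsilyl chloride, CC(C)(C)[Si](C)(C)Cl
Why: Imidazole-promoted silylation caps the phenol and the acid alike, and the far more labile silyl ester is then hydrolysed selectively by dilute acetic acid, which aryl silyl ethers tolerate, so that the phenol is blocked against lactonisation to the benzofuranone and against the bases to come.

Step 2
Reactants: 3 2-[5-bromo-2-(tert-butyldimethylsilyloxy)phenyl]acetic acid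
Product: 4 2-[5-bromo-2-(tert-butyldimethylsilyloxy)phenyl]-1-(imidazol-1-yl)ethan-1-one
Conditions: 1,1'-carbonyldiimidazole (1.1 equiv), CH2Cl2, rt until gas evolution ends; quick ice-water wash, Na2SO4, concentrate, use crude
Reagents that add atoms: 1,1'-carbonyldiimidazole, O=C(n1ccnc1)n1ccnc1
Why: Carbonyldiimidazole activation proceeds through a mixed anhydride that loses CO2, and the cold-water wash removes imidazole and surplus reagent, whose N–H proton and carbonyl group would otherwise consume enolate in step 3.

Step 3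
Reactants: 4 acyl imidazolide of step 2; 5 1,4-dioxaspiro[4.5]decan-7-one
Product: 7 8-{2-[5-bromo-2-(tert-butyldimethylsilyloxy)phenyl]acetyl}-1,4-dioxaspiro[4.5]decan-7-one, via lithium enolate 6 (not isolated)
Conditions: 5 (2.1 equiv), LiN(i-Pr)2 (2.1 equiv), THF, −78 °C; 4 in THF, −78 → −40 °C; aq NH4Cl; silica deactivated with Et3N
Reagents that add atoms: lithium diisopropylamide, [Li]N(C(C)C)C(C)C (supplies only the lithium of intermediate 6; nothing from it remains in 7)
Why: Crossed Claisen-type C-acylation of a preformed ketone enolate with an N-acylimidazole: the amide base at −78 °C takes the proton at the future C4a, on the side away from the ketal, so that no enolate carbon stands next to the ketal carbon and no alkoxide is expelled, the imidazolide favours carbon over oxygen, and the second equivalent of enolate absorbs the acidic proton of the β-diketone.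

Step 4
Reactants: 7 β-diketone of step 3
Product: 8 2-[5-bromo-2-(tert-butyldimethylsilyloxy)phenyl]-1-[7-(trimethylsilyloxy)-1,4-dioxaspiro[4.5]dec-7-en-8-yl]ethan-1-one
Conditions: TMSCl (1.5 equiv), Et3N (1.6 equiv), toluene, rt; filtration under argon, concentrate, use crude
Reagents that add atoms: trimethylsilyl chloride, C[Si](C)(C)Cl
Why: O-Silylation of an enolised β-diketone by TMSCl and a tertiary amine is the standard first stage on the way to 1,3-bis(silyloxy)dienes, and a six-membered ring prefers the endocyclic enol ether C8a=C4a, which leaves C4=O flanked only by the benzylic C3 methylene.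

Step 5
Reactants: 8 mono(trimethylsilyl) enol ether of step 4
Product: 10 8-{(Z)-2-[5-bromo-2-(tert-butyldimethylsilyloxy)phenyl]-1-(trimethylsilyloxy)ethenyl}-7-(trimethylsilyloxy)-1,4-dioxaspiro[4.5]dec-7-ene, via lithium dienolate 9 (not isolated)
Conditions: LiN(i-Pr)2 (1.1 equiv), THF, −78 °C; TMSCl (1.3 equiv), −78 → 0 °C; pentane, filtration under argon, no aqueous work-up, use at once
Reagents that add atoms: trimethylsilyl chloride, C[Si](C)(C)Cl; lithium diisopropylamide, [Li]N(C(C)C)C(C)C (lithium of intermediate 9 only)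
Why: Kinetic α'-deprotonation of the β-silyloxy enone followed by O-silylation is the standard second stage; the benzylic C3 protons are much the most acidic, so that C8 next to the ketal is left alone, a benzyl ketone gives the Z enolate, and the strong-base route avoids TMSOTf/amine mixtures, which are known to open dioxolanes to enol ethers.

Step 6
Reactants: 10 bis(trimethylsilyl) dienol ether of step 5; 11 4-(tert-butyldimethylsilyloxy)benzaldehyde
Product: 14 (2R,3S)-3-[5-bromo-2-(tert-butyldimethylsilyloxy)phenyl]-2-[4-(tert-butyldimethylsilyloxy)phenyl]-7,7-ethylenedioxy-2,3,5,6,7,8-hexahydro-4H-chromen-4-one (trans), via silylated aldol adduct 12 (not isolated), via hydroxy diketone 13 (not isolated)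
Conditions: Ti(Oi-Pr)4 (20 mol %), (R)-BINOL (20 mol %), 4 Å molecular sieves, THF, −78 → −20 °C; then CH2Cl2, anhydrous TFA (3 equiv), 0 °C → rt until the cis isomer has converged; cold aq NaHCO3
Reagents that add atoms: none
Why: The BINOL–titanium alkoxide complex binds the aldehyde oxygen and the terminal, aryl-bearing C3 of the diene attacks the exposed Re face through an open transition state, which forms C2–C3, after which silyl transfer frees the catalyst and leaves 12. TFA removes both trimethylsilyl groups and the C2 hydroxyl of 13 then adds to the ring carbonyl C8a (6-exo-trig on the keto tautomer, equivalent to a 6-endo-trig oxa-Michael addition on the enol tautomer); loss of water gives O1–C8a=C4a–C4=O and so closes ring C. The closest known type is the titanium–BINOL-catalysed vinylogous Mukaiyama aldol reaction of 1,3-bis(silyloxy)dienes from β-keto esters and β-diketones with aromatic aldehydes, finished by TFA to 2,3-dihydropyran-4-ones, a stepwise formal hetero-Diels–Alder reaction. C2 is controlled by the ligand and is retained because its C–O bond is never broken, the oxygen acting only as nucleophile, which is why the acid stage is started cold and kept no longer than needed, so that the electron-rich benzylic position does not ionise. C3, benzylic and α to C4=O, is under thermodynamic control and epimerises through the enol until both aryl groups are pseudo-equatorial, that is trans (2R,3S), so that diene geometry and simple aldol diastereoselectivity do not matter. The step needs γ over α attack, secured because C4a is fully substituted whereas C3 carries hydrogen and the largest terminal coefficient, and it needs an intact ketal, secured by an alkoxide-type Lewis acid of low acidity, by sieves and by anhydrous TFA.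

Step 7
Reactants: 15 2',4'-dihydroxyacetophenone
Product: 16 1-[2,4-bis(tert-butyldimethylsilyloxy)phenyl]ethan-1-one
Conditions: TBSCl (2.5 equiv), imidazole (3 equiv), DMAP (cat.), DMF, rt → 40 °C
Reagents that add atoms: tert-butyldimethylsilyl chloride, CC(C)(C)[Si](C)(C)Cl
Why: Routine imidazole-promoted silylation, pushed with excess reagent and gentle warming because the 2-hydroxyl is hydrogen-bonded to the ketone; the same silyl group is used as elsewhere so that one final operation removes all of them.

Step 8
Reactants: 16 bis-silylated acetophenone of step 7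
Product: 18 1-[2,4-bis(tert-butyldimethylsilyloxy)phenyl]prop-2-en-1-one, via Mannich base 17 (not isolated)
Conditions: (CH2O)n (3 equiv), i-Pr2NH·CF3CO2H (1 equiv), CF3CO2H (10 mol %), THF, reflux; stored cold over BHT, used fresh
Reagents that add atoms: paraformaldehyde (as formaldehyde), C=O; diisopropylammonium trifluoroacetate, CC(C)[NH2+]C(C)C.[O-]C(=O)C(F)(F)F (amino group of intermediate 17 only)
Why: Direct α-methylenation of an aryl methyl ketone by a Mannich reaction and spontaneous β-elimination of the hindered amine, a known preparation of aryl vinyl ketones; both phenols stay silylated because a free 2-hydroxyl would add to the enone and give a chromanone.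

Step 9
Reactants: 14 bromide of step 6; 18 aryl vinyl ketone of step 8
Product: 19 (2R,3S)-3-{5-[(E)-3-(2,4-bis(tert-butyldimethylsilyloxy)phenyl)-3-oxoprop-1-enyl]-2-(tert-butyldimethylsilyloxy)phenyl}-2-[4-(tert-butyldimethylsilyloxy)phenyl]-7,7-ethylenedioxy-2,3,5,6,7,8-hexahydro-4H-chromen-4-one
Conditions: 18 (1.5 equiv), Pd(P(t-Bu)3)2 (5 mol %), Cy2NMe (1.2 equiv), BHT (trace), toluene, rt → 45 °C
Reagents that add atoms: none
Why: Mizoroki–Heck arylation of an aryl vinyl ketone, a known route to chalcones: the bulky electron-rich phosphine lets zerovalent palladium insert into the electron-rich aryl bromide near room temperature, syn insertion at the unsubstituted terminus and syn β-hydride elimination give the E enone, the hindered amine in toluene is too weak to start retro-oxa-Michael opening at O1–C2, and coupling before ring A is unmasked means that no phenol or acidic enol can add to the vinyl ketone and no reprotection is needed.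

Step 10
Reactants: 19 ketal chalcone of step 9
Product: 20 (2R,3S)-3-{5-[(E)-3-(2,4-bis(tert-butyldimethylsilyloxy)phenyl)-3-oxoprop-1-enyl]-2-(tert-butyldimethylsilyloxy)phenyl}-2-[4-(tert-butyldimethylsilyloxy)phenyl]-2,3,5,6-tetrahydro-4H-chromene-4,7(8H)-dione
Conditions: AcOH/THF/H2O (4:1:1), 40 °C; toluene azeotrope, use crude
Reagents that add atoms: water, O
Why: Acid-catalysed ketal hydrolysis in aqueous acetic acid, a medium that cleaves cyclohexanone dioxolanes but leaves aryl silyl ethers, the vinylogous ester and the enone alone and cannot epimerise C2.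

Step 11
Reactants: 20 4,7-dione of step 10
Product: 21 (2R,3S)-3-{5-[(E)-3-(2,4-bis(tert-butyldimethylsilyloxy)phenyl)-3-oxoprop-1-enyl]-2-(tert-butyldimethylsilyloxy)phenyl}-2-[4-(tert-butyldimethylsilyloxy)phenyl]-7-hydroxychroman-4-one
Conditions: DDQ (1.05 equiv), 1,4-dioxane, rt (→ 50 °C only if needed); filtration of the hydroquinone
Reagents that add atoms: none
Why: Quinone dehydrogenation of a cyclohexenone to a phenol: the C7 ketone enolises toward C8 to the diene C7=C8–C8a=C4a, DDQ abstracts hydride from C5 to give a cation stabilised by O1 and by the C7 oxygen, loss of a C6 proton delivers the arene, and one equivalent at room temperature should spare C2–C3, whose dehydrogenation to the chromone needs forcing conditions.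

Step 12
Reactants: 21 tetrasilyl ether of step 11
Product: 22 (2R,3S)-3-{5-[(E)-3-(2,4-dihydroxyphenyl)-3-oxoprop-1-enyl]-2-hydroxyphenyl}-7-hydroxy-2-(4-hydroxyphenyl)chroman-4-one (CNP0183323.3)
Conditions: HF·pyridine (excess), pyridine, THF, polyethylene vessel, 0 °C → rt; pH 7 phosphate buffer
Reagents that add atoms: none
Why: Fluoride-driven cleavage of the four aryl silyl ethers in a slightly acidic medium, so that no phenoxide arises and neither retro-oxa-Michael opening of ring C, which would erase C2, nor cyclisation of the 2'-hydroxychalcone to a flavanone is set off.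

Compound list
1 | 2-(5-bromo-2-hydroxyphenyl)acetic acid | OC(=O)Cc1cc(Br)ccc1O | starting material
2 | tert-butyldimethylsilyl 2-[5-bromo-2-(tert-butyldimethylsilyloxy)phenyl]acetate | CC(C)(C)[Si](C)(C)OC(=O)Cc1cc(Br)ccc1O[Si](C)(C)C(C)(C)C | intermediate
3 | 2-[5-bromo-2-(tert-butyldimethylsilyloxy)phenyl]acetic acid | OC(=O)Cc1cc(Br)ccc1O[Si](C)(C)C(C)(C)C | intermediate
4 | 2-[5-bromo-2-(tert-butyldimethylsilyloxy)phenyl]-1-(imidazol-1-yl)ethan-1-one | O=C(Cc1cc(Br)ccc1O[Si](C)(C)C(C)(C)C)n1ccnc1 | intermediate
5 | 1,4-dioxaspiro[4.5]decan-7-one | O=C1CCCC2(C1)OCCO2 | starting material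
6 | lithium 1,4-dioxaspiro[4.5]dec-7-en-7-olate (kinetic enolate) | [Li]OC1=CCCC2(C1)OCCO2 | intermediate
7 | 8-{2-[5-bromo-2-(tert-butyldimethylsilyloxy)phenyl]acetyl}-1,4-dioxaspiro[4.5]decan-7-one (racemic at the enolisable carbon) | O=C(Cc1cc(Br)ccc1O[Si](C)(C)C(C)(C)C)C1CCC2(CC1=O)OCCO2 | intermediate
8 | 2-[5-bromo-2-(tert-butyldimethylsilyloxy)phenyl]-1-[7-(trimethylsilyloxy)-1,4-dioxaspiro[4.5]dec-7-en-8-yl]ethan-1-one | C[Si](C)(C)OC1=C(CCC2(C1)OCCO2)C(=O)Cc1cc(Br)ccc1O[Si](C)(C)C(C)(C)C | intermediate
9 | lithium (Z)-dienolate of 8 (deprotonated at C3) | C[Si](C)(C)OC1=C(CCC2(C1)OCCO2)/C(O[Li])=C/c1cc(Br)ccc1O[Si](C)(C)C(C)(C)C | intermediate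
10 | 8-{(Z)-2-[5-bromo-2-(tert-butyldimethylsilyloxy)phenyl]-1-(trimethylsilyloxy)ethenyl}-7-(trimethylsilyloxy)-1,4-dioxaspiro[4.5]dec-7-ene | C[Si](C)(C)OC1=C(CCC2(C1)OCCO2)/C(O[Si](C)(C)C)=C/c1cc(Br)ccc1O[Si](C)(C)C(C)(C)C | intermediate
11 | 4-(tert-butyldimethylsilyloxy)benzaldehyde | O=Cc1ccc(O[Si](C)(C)C(C)(C)C)cc1 | starting material
12 | O-trimethylsilyl aldol adduct, (R) at C2, C3 unassigned, ring enol still silylated | C[Si](C)(C)O[C@@H](c1ccc(O[Si](C)(C)C(C)(C)C)cc1)C(c1cc(Br)ccc1O[Si](C)(C)C(C)(C)C)C(=O)C1=C(O[Si](C)(C)C)CC2(CC1)OCCO2 | intermediate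
13 | δ-hydroxy β-diketone, (R) at C2, C3 and C4a unassigned | O[C@@H](c1ccc(O[Si](C)(C)C(C)(C)C)cc1)C(c1cc(Br)ccc1O[Si](C)(C)C(C)(C)C)C(=O)C1CCC2(CC1=O)OCCO2 | intermediate
14 | (2R,3S)-3-[5-bromo-2-(tert-butyldimethylsilyloxy)phenyl]-2-[4-(tert-butyldimethylsilyloxy)phenyl]-7,7-ethylenedioxy-2,3,5,6,7,8-hexahydro-4H-chromen-4-one | Brc1ccc(O[Si](C)(C)C(C)(C)C)c([C@@H]2C(=O)C3=C(CC4(OCCO4)CC3)O[C@H]2c2ccc(O[Si](C)(C)C(C)(C)C)cc2)c1 | intermediate
15 | 2',4'-dihydroxyacetophenone | CC(=O)c1ccc(O)cc1O | starting material
16 | 1-[2,4-bis(tert-butyldimethylsilyloxy)phenyl]ethan-1-one | CC(=O)c1ccc(O[Si](C)(C)C(C)(C)C)cc1O[Si](C)(C)C(C)(C)C | intermediate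
17 | 1-[2,4-bis(tert-butyldimethylsilyloxy)phenyl]-3-(diisopropylamino)propan-1-one | CC(C)N(CCC(=O)c1ccc(O[Si](C)(C)C(C)(C)C)cc1O[Si](C)(C)C(C)(C)C)C(C)C | intermediate
18 | 1-[2,4-bis(tert-butyldimethylsilyloxy)phenyl]prop-2-en-1-one | C=CC(=O)c1ccc(O[Si](C)(C)C(C)(C)C)cc1O[Si](C)(C)C(C)(C)C | intermediate
19 | (2R,3S) tetrasilylated E-chalcone with ring A as the C7 ethylene ketal | O=C(/C=C/c1ccc(O[Si](C)(C)C(C)(C)C)c([C@@H]2C(=O)C3=C(CC4(OCCO4)CC3)O[C@H]2c2ccc(O[Si](C)(C)C(C)(C)C)cc2)c1)c1ccc(O[Si](C)(C)C(C)(C)C)cc1O[Si](C)(C)C(C)(C)C | intermediate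
20 | (2R,3S) tetrasilylated E-chalcone, 2,3,5,6-tetrahydro-4H-chromene-4,7(8H)-dione | O=C(/C=C/c1ccc(O[Si](C)(C)C(C)(C)C)c([C@@H]2C(=O)C3=C(CC(=O)CC3)O[C@H]2c2ccc(O[Si](C)(C)C(C)(C)C)cc2)c1)c1ccc(O[Si](C)(C)C(C)(C)C)cc1O[Si](C)(C)C(C)(C)C | intermediate
21 | (2R,3S) tetrasilylated E-chalcone, 7-hydroxychroman-4-one | O=C(/C=C/c1ccc(O[Si](C)(C)C(C)(C)C)c([C@@H]2C(=O)c3ccc(O)cc3O[C@H]2c2ccc(O[Si](C)(C)C(C)(C)C)cc2)c1)c1ccc(O[Si](C)(C)C(C)(C)C)cc1O[Si](C)(C)C(C)(C)C | intermediate
22 | (2R,3S)-3-{5-[(E)-3-(2,4-dihydroxyphenyl)-3-oxoprop-1-enyl]-2-hydroxyphenyl}-7-hydroxy-2-(4-hydroxyphenyl)chroman-4-one | O=C(/C=C/c1ccc(O)c([C@@H]2C(=O)c3ccc(O)cc3O[C@H]2c2ccc(O)cc2)c1)c1ccc(O)cc1O | target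

Total step count: 12. Longest linear sequence: 10 steps (steps 1–6 and 9–12). Steps 7 and 8 form the side branch.

Steps most likely to fail

1. Step 6.
- What may go wrong: the hindered, aryl-bearing diene terminus may add too slowly to an electron-rich aldehyde under so mild a Lewis acid. The diene may be protodesilylated instead, facial selectivity may be poor, or C2 may ionise during the acid stage.
- Modest enantiomeric purity could be raised at 14 by crystallisation.
- Fallback, from 7 back to 14: the catalytic silyl-diene chemistry is given up for the classical γ-aldol reaction of a β-diketone dianion followed by resolution.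
- Compound 7 is treated with LiN(i-Pr)2 (2.2 equiv, THF, −78 → 0 °C) to give the dilithium dianion F1. This adds through its benzylic carbon to 11 at −78 °C to give the racemic δ-hydroxy β-diketone F2.
- TFA in CH2Cl2 closes this to the racemic trans-dihydropyranone F3. Preparative chromatography on a chiral stationary phase separates 14 from its mirror image.

2. Step 3.
- What may go wrong: proton transfer from the acidic arylacetyl methylene to the enolate (with ketene formation), O-acylation, or enolate equilibration toward C8 followed by expulsion of a ketal oxygen.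
- Fallback, from 3 back to 7: the acyl donor is replaced by an aldehyde, which a lithium enolate captures faster than it deprotonates, and the oxidation level is restored afterwards.
- Acid 3 is reduced with BH3·THF to the 2-arylethanol F4. This is oxidised with TEMPO (cat.) and PhI(OAc)2 to the arylacetaldehyde F5.
- F5 is added at −78 °C to enolate 6 to give the β-hydroxy ketone F6 as a diastereomer mixture. IBX in hot ethyl acetate oxidises it to 7.

3. Step 11.
- What may go wrong: slow hydride abstraction from a poorly enolised ketone, over-oxidation across C2–C3 with loss of both stereocentres, or oxidative damage once the free phenol has formed.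
- Fallback, from 20 to 22: ketone dehydrogenation is replaced by aromatisation of a locked cyclohexa-1,3-diene, so that no free phenol meets the oxidant.
- Dione 20 is treated with TBSOTf and Et3N (CH2Cl2, −78 → 0 °C) to give the 7-silyloxy-5,6-dihydro diene F7.
- DDQ at 0 °C removes hydride from C5 and a proton from C6 and should give the pentasilyl ether F8. The conditions of step 12 convert it directly into 22.

Further compounds
F1 | step 6 | dilithium dianion of 7 | [Li]OC1=C(CCC2(C1)OCCO2)/C(O[Li])=C/c1cc(Br)ccc1O[Si](C)(C)C(C)(C)C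
F2 | step 6 | racemic δ-hydroxy β-diketone (all stereocentres unassigned) | OC(c1ccc(O[Si](C)(C)C(C)(C)C)cc1)C(c1cc(Br)ccc1O[Si](C)(C)C(C)(C)C)C(=O)C1CCC2(CC1=O)OCCO2
F3 | step 6 | racemic trans-dihydropyranone (14 plus its (2S,3R) mirror image; the mirror image is drawn) | Brc1ccc(O[Si](C)(C)C(C)(C)C)c([C@H]2C(=O)C3=C(CC4(OCCO4)CC3)O[C@@H]2c2ccc(O[Si](C)(C)C(C)(C)C)cc2)c1
F4 | step 3 | 2-[5-bromo-2-(tert-butyldimethylsilyloxy)phenyl]ethan-1-ol | OCCc1cc(Br)ccc1O[Si](C)(C)C(C)(C)C
F5 | step 3 | 2-[5-bromo-2-(tert-butyldimethylsilyloxy)phenyl]acetaldehyde | O=CCc1cc(Br)ccc1O[Si](C)(C)C(C)(C)C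
F6 | step 3 | 8-{2-[5-bromo-2-(tert-butyldimethylsilyloxy)phenyl]-1-hydroxyethyl}-1,4-dioxaspiro[4.5]decan-7-one (diastereomer mixture) | OC(Cc1cc(Br)ccc1O[Si](C)(C)C(C)(C)C)C1CCC2(CC1=O)OCCO2
F7 | step 11 | (2R,3S) pentasilylated 7-silyloxy-2,3,5,6-tetrahydro-4H-chromen-4-one | O=C(/C=C/c1ccc(O[Si](C)(C)C(C)(C)C)c([C@@H]2C(=O)C3=C(C=C(O[Si](C)(C)C(C)(C)C)CC3)O[C@H]2c2ccc(O[Si](C)(C)C(C)(C)C)cc2)c1)c1ccc(O[Si](C)(C)C(C)(C)C)cc1O[Si](C)(C)C(C)(C)C
F8 | step 11 | (2R,3S) pentasilyl ether of the target | O=C(/C=C/c1ccc(O[Si](C)(C)C(C)(C)C)c([C@@H]2C(=O)c3ccc(O[Si](C)(C)C(C)(C)C)cc3O[C@H]2c2ccc(O[Si](C)(C)C(C)(C)C)cc2)c1)c1ccc(O[Si](C)(C)C(C)(C)C)cc1O[Si](C)(C)C(C)(C)C
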